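We have to choose how long to leave these flasks, so we count turnovers of J against the G charged and do not follow the clock.

common to all: J 0.060 M; G 0.0720 M
- epsilon: time 50 s
- beta: time 100 s
- zeta: time 200 s

    J + G → J.G, rate k1*[J]^0.5*[G]^0.5 (k1 = 0.031 s⁻¹)
    G + J.G → G.J.G (k2 = 5.8 M⁻¹ s⁻¹)
    2 G → G2 (k3 = 0.47 M⁻¹ s⁻¹)

1. which of these there is most of at the end, counted by the J in it, epsilon (J / J.G / G.J.G)
2. which of these there is most of at the end, counted by the J in it, beta (J / J.G / G.J.G)
3. which of these there is most of at the end, counted by the J in it, zeta (J / J.G / G.J.G)
4. amount of the one of these that there is most of at the end, in percent of the J charged, epsilon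
5. amount of the one of these that there is most of at the end, in percent of the J charged, beta
6. amount of the one of these that there is most of at the end, in percent of the J charged, zeta

First a look at the clock. At the start, the step making J.G and the dimerisation together would use up the charge of G in 10.4 s. The pace falls as [G] falls, so this is a rough scale, but it is shorter than the 50 s of epsilon. On that comparison we treat G as the limiting reagent and ask what its charge can buy.

Our small table has one row for each place a G can go, and each entry is the G charged per J turned:

- Making J.G: 1.
- Making G.J.G: 1 more, for a J that goes through.
- Making G2: the rate at which the dimerisation uses G, divided by the rate of the step making J.G. This ratio is 2.39 at the start and falls with [G] while [J] is held. Taken at half the charge of G, with [J] still at its charge, it is 0.846.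

Reading down the column gives the G bill 2.85, the G paid for each J taken through to G.J.G, dimerisation included.

The second row is not paid by J.G still standing. Where the making of J.G and its capture by G go at equal rates, at that same [G] and with [J] at its charge, [J.G] stands at 0.00690 M, and we add this back to the charge. So 0.0720 M of G, with that refund, turns 0.0277 M of J. Our reckoning for epsilon puts most of the J in J, at 53.8 %, and beta and zeta have the same charges.

The forecast says J in each flask, at 51 % in epsilon, 51 % in beta and 51 % in zeta, on the ground that “Everything therefore stops before 50 s”. Its figure stands a little below ours.

The flasks give J as the largest holder, at 51.6 % in epsilon, 51.6 % in beta and 51.6 % in zeta. In epsilon, G stands at 7.13 % of its charge after 25.0 s and 0 % after 50.0 s, and the reading of J is unchanged at ten times the time. Now take the neighbour of zeta with 0.24 M of J. Its bill is 2.42, and with a refund of 0.0138 M the bill leaves 85.2 % of its J. That flask ends with 84.6 % of its J.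

The constants are invented; no experiment stands behind them.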